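**Assumption:** the target SMILES has no stereocentres or stereogenic double bonds (robustol is achiral), so there is no enantiomer to control. The carbinol centres and the E/Z alkene created along the way are carried as mixtures and erased in step 5.

## Retrosynthetic overview

1. Robustol ⇐ its tri‑O‑methyl ether (global ArO–Me cleavage last).
2. Saturated C14 bridge ⇐ macrocyclic alkene‑diol, by one‑pot alkene hydrogenation and benzylic C–OH hydrogenolysis.
3. 22‑membered ring ⇐ acyclic bis(oct‑7‑enyl carbinol) by ring‑closing metathesis at the centre of the bridge (C7–C8). This is the only ring formed.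
4. Both arms ⇐ diaryl ether dialdehyde + 2 hept‑6‑enylMgBr, the Grignard made from 7‑bromohept‑1‑ene (8 + 8 − 2 = 14 bridge carbons).
5. Diaryl ether ⇐ syringaldehyde + 3‑bromo‑5‑methoxybenzaldehyde (Ullmann O‑arylation); both arenes are commercial.

## Route

**Step 1**
Reactants: 1, syringaldehyde (4‑hydroxy‑3,5‑dimethoxybenzaldehyde); 2, 3‑bromo‑5‑methoxybenzaldehyde
Product: 3, 4‑(3‑formyl‑5‑methoxyphenoxy)‑3,5‑dimethoxybenzaldehyde
Conditions: CuI (10–20 mol %), picolinic acid (20–40 mol %), K3PO4 (2 equiv), DMSO, 90–110 °C, Ar; 1 in slight excess
Reagents that add atoms: none (both partners are numbered reactants)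
Why: Cu(I)/picolinic acid Ullmann‑type O‑arylation is designed for di‑ortho‑substituted phenols; the aryl bromide is unhindered and mildly activated by the meta‑CHO, and the non‑enolisable aldehydes tolerate anhydrous phosphate base.

**Step 2**
Reactants: 4, 7‑bromohept‑1‑ene
Product: 5, hept‑6‑enylmagnesium bromide (about 0.5 M THF solution, titrated and used directly in step 3)
Conditions: Mg turnings (1.2 equiv), cat. I2, THF, rt → 40 °C, Ar
Reagents that add atoms: magnesium, [Mg]
Why: Grignard formation by Mg insertion into the primary C–Br bond; the terminal alkene is too remote to cyclise onto the transient radical at a competitive rate.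

**Step 3**
Reactants: 3, dialdehyde; 5, hept‑6‑enylmagnesium bromide (about 2.6 equiv)
Product: 6, 1‑[4‑[3‑(1‑hydroxyoct‑7‑enyl)‑5‑methoxyphenoxy]‑3,5‑dimethoxyphenyl]oct‑7‑en‑1‑ol (mixture of diastereomers, racemic)
Conditions: 5 added to 3, THF, 0 °C → rt; aq. NH4Cl
Reagents that add atoms: none (both partners are numbered reactants; two hept‑6‑enyl groups are delivered from 5)
Why: Double Grignard 1,2‑addition to two non‑enolisable aryl aldehydes installs both arms with saturated attachment to the rings, so no styrenyl alkene is present to interfere with metathesis; the carbinol configuration is irrelevant.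

**Step 4**
Reactants: 6, diene diol
Product: 7, 22‑membered macrocyclic diaryl ether whose C14 bridge carries OH at C‑1 and C‑14 and a C7=C8 double bond (E/Z and diastereomer mixture)
Conditions: Grubbs II (5–10 mol %), CH2Cl2, 1–2 mM, 40 °C (slow addition of 6); ethylene swept out with Ar
Reagents that add atoms: none (ethylene is lost)
Why: Ring‑closing metathesis of two unhindered terminal alkenes to a large, unstrained ring under high dilution; Ru carbenes tolerate the free, non‑allylic alcohols, and alkene geometry does not matter.

**Step 5**
Reactants: 7, macrocyclic alkene diol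
Product: 8, tri‑O‑methylrobustol (saturated C14 bridge, three ArOMe groups)
Conditions: H2 (1–4 atm), 10 % Pd/C, EtOAc–AcOH, cat. HClO4, rt
Reagents that add atoms: none (hydrogen only)
Why: Catalytic hydrogenation saturates the alkene while acid‑promoted Pd hydrogenolysis removes both secondary benzylic hydroxyls; the diaryl ether and aryl methyl ethers are inert, and all stereo‑elements are erased.

**Step 6**
Reactants: 8, tri‑O‑methylrobustol
Product: 9, robustol
Conditions: BBr3 (6–8 equiv), CH2Cl2, −78 °C → rt; MeOH then H2O quench
Reagents that add atoms: none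
Why: Lewis‑acid demethylation by BBr3 cleaves the three aryl methyl ethers (including the flanking 2,6‑pair) without touching the diaryl ether C–O bonds or the alkyl bridge.

## Compound list

1 | syringaldehyde (4‑hydroxy‑3,5‑dimethoxybenzaldehyde) | COc1cc(C=O)cc(OC)c1O | starting material
2 | 3‑bromo‑5‑methoxybenzaldehyde | COc1cc(Br)cc(C=O)c1 | starting material
3 | 4‑(3‑formyl‑5‑methoxyphenoxy)‑3,5‑dimethoxybenzaldehyde | COc1cc(C=O)cc(c1)Oc1c(OC)cc(C=O)cc1OC | intermediate
4 | 7‑bromohept‑1‑ene | BrCCCCCC=C | starting material
5 | hept‑6‑enylmagnesium bromide (THF solution, used without isolation) | C=CCCCCC[Mg]Br | intermediate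
6 | 1‑[4‑[3‑(1‑hydroxyoct‑7‑enyl)‑5‑methoxyphenoxy]‑3,5‑dimethoxyphenyl]oct‑7‑en‑1‑ol (diastereomer mixture) | COc1cc(C(O)CCCCCC=C)cc(c1)Oc1c(OC)cc(cc1OC)C(O)CCCCCC=C | intermediate
7 | macrocyclic alkene diol (22‑membered ring; bridge C‑1/C‑14 OH, C7=C8 alkene; E/Z and diastereomer mixture) | COc1cc2cc(c1)Oc1c(OC)cc(cc1OC)C(O)CCCCCC=CCCCCCC2O | intermediate
8 | tri‑O‑methylrobustol | COc1cc2cc(c1)Oc1c(OC)cc(cc1OC)CCCCCCCCCCCCCC2 | intermediate
9 | robustol | Oc1cc2cc(c1)Oc1c(O)cc(cc1O)CCCCCCCCCCCCCC2 | target

## Summary

Total steps: 6 (five isolated products; the Grignard solution from step 2 is used directly in step 3).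
Longest linear sequence: 5 steps (1/2 → 3 → 6 → 7 → 8 → 9, or equally 4 → 5 → 6 → 7 → 8 → 9).

Three steps most likely to fail, with fallbacks:

1. **Step 1, Ullmann coupling.** The phenol is di‑ortho‑substituted and electron‑poor. Fallback: change the C–O bond‑forming manifold to a room‑temperature oxidative Chan–Lam–Evans coupling of 1 with (3‑formyl‑5‑methoxyphenyl)boronic acid (by Miyaura borylation of 2 if not purchased), using Cu(OAc)2, pyridine, 4 Å MS, CH2Cl2, air.
2. **Step 4, RCM macrocyclisation.** Oligomerisation may compete in forming the 22‑membered ring. Fallback: change the ring‑closing bond. Join two separately functionalised arenes through the C14 chain first (each aldehyde + hept‑6‑enylMgBr, then intermolecular cross‑metathesis and reduction), and close the macrocycle by intramolecular Ullmann diaryl ether formation under high dilution.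
3. **Step 5, double benzylic hydrogenolysis.** The ring‑A carbinol, with only meta oxygens, may resist C–OH cleavage. Fallback: avoid benzylic oxygen altogether. Reduce 3 with NaBH4, convert to the bis(benzyl bromide) with PBr3, and run a Li2CuCl4‑catalysed sp3–sp3 coupling with 5 to give the deoxy diene directly; RCM and plain hydrogenation then give 8.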